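Decide first to reckon a balance, not a rate. In each earlier run the X readings scatter about a level line from the first reading on, with a scatter of 1 percentage point, and the flask's 2.5 min is longer than the last reading at 120 s.

| setting | north-east | south-west | south | flask |
|---|---|---|---|---|
| X | 23 mM | 23 mM | 46 mM | 23 mM |
| Q | 17 mM | 26 mM | 34.5 mM | 34.5 mM |
| remark | run made earlier | run made earlier | run made earlier |  |
| time |  |  |  | 2.5 min |

| run | time / s | X / % | Z / % |
|---|---|---|---|
| north-east | 25.0 | 84.7 | 2.3 |
| north-east | 50.0 | 83.1 | 2.0 |
| north-east | 80.0 | 83.5 | 2.3 |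
| north-east | 90.0 | 84.4 | 2.2 |
| north-east | 120 | 83.5 | 1.6 |
| south-west | 10.0 | 76.9 | 2.3 |
| south-west | 20.0 | 75.7 | 2.8 |
| south-west | 30.0 | 73.4 | 2.4 |
| south-west | 60.0 | 75.6 | 4.3 |
| south-west | 120 | 76.8 | 1.9 |
| south | 10.0 | 76.9 | 1.1 |
| south | 20.0 | 73.4 | 4.1 |
| south | 30.0 | 75.6 | 4.7 |
| south | 60.0 | 75.0 | 3.9 |
| south | 120 | 73.7 | 5.1 |

(standard deviation of a reading: 1 percentage point)

* conversion of X at 2.5 min
* amount of Z at 2.5 min, in percent of the X charged

- the numbers in the tables scatter by 1 percentage point (one standard deviation)

Average the X readings of each run, count one Q lost per X bound, and set free [Q] beside r, the ratio of bound to free X: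

- North-east: X left 83.8%, free [Q] 13.3 mM, r 0.193, common logarithm of r −0.715
- South-west: X left 75.7%, free [Q] 20.4 mM, r 0.321, common logarithm of r −0.493
- South: X left 74.9%, free [Q] 23.0 mM, r 0.335, common logarithm of r −0.475

Read the first row against the last: the logarithm of free [Q] rises by 0.238 and that of r by 0.240, a slope of 1.01. The middle row was charged with half the X of the last, and its r still follows its free [Q]. So keep K 0.0149 /mM, r divided by free [Q], the apparent equilibrium constant, as a reading.

Put K into the balance for the flask and 6.74 mM of X is bound, a conversion of 29.3%. This reckoning sets no figure on Z.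

The forecast, holding that this “looks like a fast equilibrium”, gives 29.5%, a little above your 29.3%, and 3.6% of Z.

The flask gives 32.6% and 5.62%, both within the forecast's margins.

    Q + E ⇌ D (K = 10.0 /M, k = 1.37 /M/s)
    Q + E ⇌ Z (K = 10.6 /M, k = 0.773 /M/s)
    X + Q ⇌ E (K = 13.1 /M, k = 3.82 /M/s)

The reckoning with K falls 3.3 points short of the flask. At 2.50 min E holds 21.6% of the X charged in the flask, while Z and D, each carrying a second Q, hold 5.62% and 5.30%. Now take the neighbour flask, with 21 mM of Q and X and time unchanged: K gives 19.7%, and the simulation gives 20.6%. Counted the same way, r over free [Q] is 0.0160 /mM in that neighbour and 0.0179 /mM in the flask.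

The earlier runs and the new flask come from a simulation for an exercise; noise was put on by code.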